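**Retrosynthetic overview**

1. The target is reached last by phenol desilylation and, before that, SN2 displacement (inversion) of a C8 allylic mesylate by H2O2; the C8 alcohol comes from CBS reduction of a ring α-methylene ketone.
2. The coumarate is attached by Steglich acylation of the C1 alcohol with O-silylated p-coumaric acid.
3. The eleven-membered carbocycle (second ring formed, the only one kept) comes from ring-closing metathesis that makes the Z-trisubstituted C3=C4 alkene of an acyclic hydroxy enone.
4. The hydroxy enone comes from a δ-lactone and 2-lithiohexa-1,5-diene; the lactone (a temporary oxane, first ring formed, opened again) comes from a lactol.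
5. Key step: enantioselective mono-methallylboration of the symmetric dialdehyde 3,3-dimethylpentanedial, which tells its two ends apart and sets C1; the untouched aldehyde is stored as the lactol.

Assumption: 3,3-dimethylpentane-1,5-diol, 2,3-dibromopropene, allylmagnesium bromide and p-coumaric acid are bought, and the ring alkene is Z (ring carbons cis) as the SMILES states.

**Route**

Step 1
Reactants: 1 3,3-dimethylpentane-1,5-diol
Product: 2 3,3-dimethylpentanedial
Conditions: (COCl)2, DMSO, CH2Cl2, −78 °C; Et3N, −78 to 0 °C; used crude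
Reagents that add atoms: none
Why: Swern oxidation turns both primary alcohols into alkoxysulfonium salts before any aldehyde is released, so the symmetric dialdehyde forms without passing through the lactol that other oxidants carry on to a lactone; no stereocentre is involved.

Step 2
Reactants: 2 3,3-dimethylpentanedial
Product: 5 (6S)-4,4-dimethyl-6-(2-methylprop-2-en-1-yl)oxan-2-ol (anomer mixture), via Ipc2B borinate 3 (not isolated), via hydroxy aldehyde 4 (not isolated)
Conditions: (−)-Ipc2BOMe (1.0 equiv), 2-methylallylmagnesium chloride (0.95 equiv), Et2O, −78 °C to rt; cannulated into 2 (3 equiv), Et2O, −78 °C; pH 7 buffer, MeOH, 30% H2O2, 0 °C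
Reagents that add atoms: 2-methylallylmagnesium chloride, CC(=C)C[Mg]Cl
Why: Brown asymmetric methallylboration through a chair Zimmerman–Traxler transition state, in which the isopinocampheyl groups from (+)-α-pinene send the allyl unit to the Si face of one aldehyde and set the carbinol centre (5S in 4, later C1 of the ring), while the excess of cheap dialdehyde and collapse of the mono-adduct to the lactol hold back a second addition.

Step 3
Reactants: 5 (6S)-4,4-dimethyl-6-(2-methylprop-2-en-1-yl)oxan-2-ol
Product: 6 (6S)-4,4-dimethyl-6-(2-methylprop-2-en-1-yl)oxan-2-one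
Conditions: TEMPO (10 mol %), PhI(OAc)2, CH2Cl2, rt
Reagents that add atoms: none
Why: Oxoammonium (TEMPO) oxidation of the lactol C–H gives the δ-lactone, which holds the two ends at different oxidation levels and masks the C1 oxygen; the stereocentre is not touched.

Step 4
Reactants: 7 2,3-dibromoprop-1-ene; 8 allylmagnesium bromide
Product: 9 2-bromohexa-1,5-diene
Conditions: Et2O, 0 °C to rt
Reagents that add atoms: none
Why: Grignard allylic substitution (Wurtz-type allyl–allyl coupling) at the allylic C–Br bond, where SN2 and SN2′ attack give the same product and the vinylic bromide is inert.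

Step 5
Reactants: 6 (6S)-4,4-dimethyl-6-(2-methylprop-2-en-1-yl)oxan-2-one; 9 2-bromohexa-1,5-diene
Product: 11 (10S)-10-hydroxy-8,8,12-trimethyl-5-methylidenetrideca-1,12-dien-6-one, via hexa-1,5-dien-2-yllithium 10 (not isolated)
Conditions: 9, t-BuLi (2 equiv), Et2O, −78 °C; then 6, −78 °C; AcOH, THF, −78 °C
Reagents that add atoms: none
Why: Bromine–lithium exchange followed by a single acyl addition of the alkenyllithium to the δ-lactone, whose tetrahedral lithium alkoxide survives at −78 °C so the enone is released only on quench; no new stereocentre is formed and 11 equilibrates with its cyclic hemiketal.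

Step 6
Reactants: 11 (10S)-10-hydroxy-8,8,12-trimethyl-5-methylidenetrideca-1,12-dien-6-one
Product: 12 (5Z,8R)-8-hydroxy-6,10,10-trimethyl-2-methylidenecycloundec-5-en-1-one
Conditions: second-generation Hoveyda–Grubbs catalyst (10 mol %), 1,4-benzoquinone (20 mol %), toluene (1 mM), 80 °C, Ar sparge
Reagents that add atoms: none
Why: Ring-closing metathesis between the vinyl and the methallyl alkene (the enone methylene is inert) closes the eleven-membered ring, and the Z olefin is expected because closure through the hemiketal form, with both arms cis on the oxane, makes a nine-membered oxa-bridged ring that can only hold a cis alkene.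

Step 7
Reactants: 13 p-coumaric acid
Product: 15 (2E)-3-[4-(tert-butyldimethylsilyloxy)phenyl]prop-2-enoic acid, via bis-silyl ester 14 (not isolated)
Conditions: TBSCl (2.3 equiv), imidazole, DMF, rt; then AcOH, THF, H2O, rt
Reagents that add atoms: tert-butyldimethylsilyl chloride, CC(C)(C)[Si](C)(C)Cl
Why: Silylation of both the phenol and the acid, then selective hydrolysis of the much more labile silyl ester, leaves the acid free and the phenol masked for the later mesylation.

Step 8
Reactants: 12 (5Z,8R)-8-hydroxy-6,10,10-trimethyl-2-methylidenecycloundec-5-en-1-one; 15 (2E)-3-[4-(tert-butyldimethylsilyloxy)phenyl]prop-2-enoic acid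
Product: 16 (1R,3Z)-3,10,10-trimethyl-7-methylidene-8-oxocycloundec-3-en-1-yl (2E)-3-[4-(tert-butyldimethylsilyloxy)phenyl]prop-2-enoate
Conditions: DCC, DMAP (cat.), CH2Cl2, 0 °C to rt
Reagents that add atoms: none
Why: Steglich esterification acylates the secondary alcohol of the open hydroxy-ketone form (draining the transannular hemiketal) without touching the C–O bond, so C1 keeps its configuration.

Step 9
Reactants: 16 (1R,3Z)-3,10,10-trimethyl-7-methylidene-8-oxocycloundec-3-en-1-yl (2E)-3-[4-(tert-butyldimethylsilyloxy)phenyl]prop-2-enoate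
Product: 17 (1R,3Z,8R)-8-hydroxy-3,10,10-trimethyl-7-methylidenecycloundec-3-en-1-yl (2E)-3-[4-(tert-butyldimethylsilyloxy)phenyl]prop-2-enoate
Conditions: (S)-2-methyl-CBS-oxazaborolidine (0.5 equiv), catecholborane, toluene, −78 °C
Reagents that add atoms: none
Why: Corey–Bakshi–Shibata reduction, in which the ketone binds the (S)-oxazaborolidine anti to the α-branched alkenyl (large) group and takes hydride 1,2 to give the 8R allylic alcohol, leaving the cinnamate and silyl ether alone.

Step 10
Reactants: 17 (1R,3Z,8R)-8-hydroxy-3,10,10-trimethyl-7-methylidenecycloundec-3-en-1-yl (2E)-3-[4-(tert-butyldimethylsilyloxy)phenyl]prop-2-enoate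
Product: 19 (1R,3Z,8S)-8-hydroperoxy-3,10,10-trimethyl-7-methylidenecycloundec-3-en-1-yl (2E)-3-[4-(tert-butyldimethylsilyloxy)phenyl]prop-2-enoate, via allylic mesylate 18 (not isolated)
Conditions: MsCl, Et3N, CH2Cl2, −65 °C; then anhydrous H2O2 (excess) in Et2O, −78 to −20 °C
Reagents that add atoms: methanesulfonyl chloride, CS(=O)(=O)Cl (atoms stay only in 18); hydrogen peroxide, OO
Why: Mesylation then SN2 displacement by the α-effect nucleophile H2O2 inverts C8 (8R to 8S) under cold, neutral conditions that spare the cinnamate, the silyl ether and the alkenes, and SN2′ attack is disfavoured because it would put a second trisubstituted alkene into the ring.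

Step 11
Reactants: 19 (1R,3Z,8S)-8-hydroperoxy-3,10,10-trimethyl-7-methylidenecycloundec-3-en-1-yl (2E)-3-[4-(tert-butyldimethylsilyloxy)phenyl]prop-2-enoate
Product: 20 (1R,3Z,8S)-8-hydroperoxy-3,10,10-trimethyl-7-methylidenecycloundec-3-en-1-yl (2E)-3-(4-hydroxyphenyl)prop-2-enoate
Conditions: KHF2, MeOH, rt
Reagents that add atoms: none
Why: Fluoride-mediated cleavage of the aryl silyl ether in a slightly acidic medium frees the phenol without the base that would trigger Kornblum–DeLaMare decomposition of the secondary hydroperoxide; no stereocentre is touched.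

**Compound list**

1 | 3,3-dimethylpentane-1,5-diol | OCCC(C)(C)CCO | starting material
2 | 3,3-dimethylpentanedial | O=CCC(C)(C)CC=O | intermediate
3 | (5S)-5-(diisopinocampheylboranyloxy)-3,3,7-trimethyloct-7-enal, Ipc groups from (+)-α-pinene | CC(=C)C[C@H](OB([C@@H]1C[C@@H]2C[C@H]([C@H]1C)C2(C)C)[C@@H]1C[C@@H]2C[C@H]([C@H]1C)C2(C)C)CC(C)(C)CC=O | intermediate
4 | (5S)-5-hydroxy-3,3,7-trimethyloct-7-enal | CC(=C)C[C@H](O)CC(C)(C)CC=O | intermediate
5 | (6S)-4,4-dimethyl-6-(2-methylprop-2-en-1-yl)oxan-2-ol (anomer mixture) | CC(=C)C[C@H]1CC(C)(C)CC(O)O1 | intermediate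
6 | (6S)-4,4-dimethyl-6-(2-methylprop-2-en-1-yl)oxan-2-one | CC(=C)C[C@H]1CC(C)(C)CC(=O)O1 | intermediate
7 | 2,3-dibromoprop-1-ene | C=C(Br)CBr | starting material
8 | allylmagnesium bromide | C=CC[Mg]Br | starting material
9 | 2-bromohexa-1,5-diene | C=C(Br)CCC=C | intermediate
10 | hexa-1,5-dien-2-yllithium | [Li]C(=C)CCC=C | intermediate
11 | (10S)-10-hydroxy-8,8,12-trimethyl-5-methylidenetrideca-1,12-dien-6-one | CC(=C)C[C@H](O)CC(C)(C)CC(=O)C(=C)CCC=C | intermediate
12 | (5Z,8R)-8-hydroxy-6,10,10-trimethyl-2-methylidenecycloundec-5-en-1-one | C=C1CC/C=C(/C)C[C@H](O)CC(C)(C)CC1=O | intermediate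
13 | p-coumaric acid, (2E)-3-(4-hydroxyphenyl)prop-2-enoic acid | OC(=O)/C=C/c1ccc(O)cc1 | starting material
14 | tert-butyldimethylsilyl (2E)-3-[4-(tert-butyldimethylsilyloxy)phenyl]prop-2-enoate | CC(C)(C)[Si](C)(C)OC(=O)/C=C/c1ccc(O[Si](C)(C)C(C)(C)C)cc1 | intermediate
15 | (2E)-3-[4-(tert-butyldimethylsilyloxy)phenyl]prop-2-enoic acid | OC(=O)/C=C/c1ccc(O[Si](C)(C)C(C)(C)C)cc1 | intermediate
16 | (1R,3Z)-3,10,10-trimethyl-7-methylidene-8-oxocycloundec-3-en-1-yl (2E)-3-[4-(tert-butyldimethylsilyloxy)phenyl]prop-2-enoate | C=C1CC/C=C(/C)C[C@H](OC(=O)/C=C/c2ccc(O[Si](C)(C)C(C)(C)C)cc2)CC(C)(C)CC1=O | intermediate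
17 | (1R,3Z,8R)-8-hydroxy-3,10,10-trimethyl-7-methylidenecycloundec-3-en-1-yl (2E)-3-[4-(tert-butyldimethylsilyloxy)phenyl]prop-2-enoate | C=C1CC/C=C(/C)C[C@H](OC(=O)/C=C/c2ccc(O[Si](C)(C)C(C)(C)C)cc2)CC(C)(C)C[C@H]1O | intermediate
18 | (1R,3Z,8R)-8-(methanesulfonyloxy)-3,10,10-trimethyl-7-methylidenecycloundec-3-en-1-yl (2E)-3-[4-(tert-butyldimethylsilyloxy)phenyl]prop-2-enoate | C=C1CC/C=C(/C)C[C@H](OC(=O)/C=C/c2ccc(O[Si](C)(C)C(C)(C)C)cc2)CC(C)(C)C[C@H]1OS(C)(=O)=O | intermediate
19 | (1R,3Z,8S)-8-hydroperoxy-3,10,10-trimethyl-7-methylidenecycloundec-3-en-1-yl (2E)-3-[4-(tert-butyldimethylsilyloxy)phenyl]prop-2-enoate | C=C1CC/C=C(/C)C[C@H](OC(=O)/C=C/c2ccc(O[Si](C)(C)C(C)(C)C)cc2)CC(C)(C)C[C@@H]1OO | intermediate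
20 | (1R,3Z,8S)-8-hydroperoxy-3,10,10-trimethyl-7-methylidenecycloundec-3-en-1-yl (2E)-3-(4-hydroxyphenyl)prop-2-enoate | C=C1CC/C=C(/C)C[C@H](OC(=O)/C=C/c2ccc(O)cc2)CC(C)(C)C[C@@H]1OO | target

**Step count and risks**

Total: 11 steps. Longest linear sequence: 9 steps (1, 2, 3, 5, 6, 8, 9, 10, 11); steps 4 and 7 make the two side pieces.

Step 6 is the least secure. The open form of 11 may oligomerise, or the ring may close to the E olefin. The fallback sets out from 11 and comes back at 12. Compound 11 is first locked in its ring form as the methyl ketal (2S,6S)-2-(hexa-1,5-dien-2-yl)-2-methoxy-4,4-dimethyl-6-(2-methylprop-2-en-1-yl)oxane F1 (MeOH, HC(OMe)3, CSA cat., rt; acid equilibration gives the anomer with axial methoxy and both carbon arms equatorial and cis). Ring-closing metathesis of F1 (second-generation Grubbs catalyst, toluene, 80 °C) then has to form only a nine-membered oxygen-bridged ring, which enforces the cis olefin, and gives (1R,3Z,8S)-8-methoxy-3,10,10-trimethyl-7-methylidene-12-oxabicyclo[6.3.1]dodec-3-ene F2. Hydrolysis of the ketal (1 M HCl, THF) returns 12.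

Step 10 is the second risk. Neutral H2O2 may react too slowly with 18, or give SN2′ and ionisation products, or the product may decompose with the amine present. The fallback sets out from 18 and comes back at 19. The cold mesylate is treated with the preformed potassium salt of 2-methoxypropan-2-yl hydroperoxide (KOt-Bu, 18-crown-6, THF, −40 to 0 °C), a stronger but weakly basic peroxide nucleophile that still displaces with inversion. This gives the peroxyketal (1R,3Z,8S)-8-[(2-methoxypropan-2-yl)peroxy]-3,10,10-trimethyl-7-methylidenecycloundec-3-en-1-yl (2E)-3-[4-(tert-butyldimethylsilyloxy)phenyl]prop-2-enoate F3, which can be purified. Mild acid (AcOH, THF, H2O) then unmasks the hydroperoxide 19.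

Step 2 is the third risk. The dialdehyde is hard to handle and bis-methallylation may not be held back well enough. The fallback sets out from 1 and comes back at 6, with the two ends differentiated before the allylation. Diol 1 is lactonised (TEMPO, PhI(OAc)2) to 4,4-dimethyloxan-2-one F4 and reduced (i-Bu2AlH, CH2Cl2, −78 °C) to the lactol 4,4-dimethyloxan-2-ol F5, which has only one aldehyde equivalent. The same Brown reagent converts F5, by way of the borinate (5S)-5-(diisopinocampheylboranyloxy)-3,3,7-trimethyloct-7-en-1-ol F6, into the diol (5S)-3,3,7-trimethyloct-7-ene-1,5-diol F7. Oxidative lactonisation of F7 (TEMPO, PhI(OAc)2) gives 6.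

**Further compounds**

F1 | step 6 | (2S,6S)-2-(hexa-1,5-dien-2-yl)-2-methoxy-4,4-dimethyl-6-(2-methylprop-2-en-1-yl)oxane | CC(=C)C[C@H]1CC(C)(C)C[C@@](OC)(C(=C)CCC=C)O1
F2 | step 6 | (1R,3Z,8S)-8-methoxy-3,10,10-trimethyl-7-methylidene-12-oxabicyclo[6.3.1]dodec-3-ene | C=C1CC/C=C(/C)C[C@H]2CC(C)(C)C[C@]1(OC)O2
F3 | step 10 | (1R,3Z,8S)-8-[(2-methoxypropan-2-yl)peroxy]-3,10,10-trimethyl-7-methylidenecycloundec-3-en-1-yl (2E)-3-[4-(tert-butyldimethylsilyloxy)phenyl]prop-2-enoate | C=C1CC/C=C(/C)C[C@H](OC(=O)/C=C/c2ccc(O[Si](C)(C)C(C)(C)C)cc2)CC(C)(C)C[C@@H]1OOC(C)(C)OC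
F4 | step 2 | 4,4-dimethyloxan-2-one | O=C1CC(C)(C)CCO1
F5 | step 2 | 4,4-dimethyloxan-2-ol | OC1CC(C)(C)CCO1
F6 | step 2 | (5S)-5-(diisopinocampheylboranyloxy)-3,3,7-trimethyloct-7-en-1-ol, Ipc groups from (+)-α-pinene | CC(=C)C[C@H](OB([C@@H]1C[C@@H]2C[C@H]([C@H]1C)C2(C)C)[C@@H]1C[C@@H]2C[C@H]([C@H]1C)C2(C)C)CC(C)(C)CCO
F7 | step 2 | (5S)-3,3,7-trimethyloct-7-ene-1,5-diol | CC(=C)C[C@H](O)CC(C)(C)CCO
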